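Retrosynthesis: the triene is cut back to a C7 ethynyl group (from a C7 nitrile); the C5–O bond is traced through a 1,3-transposition to an allyl selenide; ring A is cut at C8–C9 and C5–C6; ring B goes back to 2-methylcyclohexane-1,3-dione.
Forward: ring B is made first with its quaternary C10, the C1 bromide, a C9 iodide and the C4 methylene; ring A is then closed onto it in one pot by a [3+3] annulation with a 2-cyanoallyl unit; the C5 carbinol is re-set and the side chain is built last.
Enabling feature: in ring A the carbinol carbon C5 (a ketone carbon in the precursor) and C9 (a CH2 on the adjacent quaternary C10) are 1,3-related as electrophile and radical donor, and C6–C7–C8 is a three-carbon unit that is nucleophilic at C6 as an allylzinc and radical-accepting at C8 as an acrylonitrile.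
Stereochemistry: C10 and C1 from an enzymatic desymmetrization followed by SN2 inversion at C1; C5 from a [2,3] shift of an allyl selenoxide anti to the C10 methyl; C7 by equilibration to the equatorial position; alkene geometry from syn-carbometalation and stereoretentive cross-coupling.

Key step: step 6

Atom labels used below: ring B = C1 (CHBr), C2, C3, C4 (bearing the exocyclic C15), C5 (carbinol), C10 (bearing the angular methyl); ring A = C5, C6, C7 (bearing the side chain), C8, C9, C10.
Assumption: baker's yeast is taken to reduce 3 in the same sense as it reduces 2-allyl-2-methylcyclohexane-1,3-dione, giving the (1S,2S)-hydroxy ester with the hydroxyl cis to the acetate arm; an enantiocomplementary ketoreductase would be used if a given preparation gave the antipode.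
Where a centre is a mixture that converges later, its SMILES carries no descriptor.

Step 1
Reactants: 1 2-methylcyclohexane-1,3-dione; 2 ethyl bromoacetate
Product: 3 ethyl 2-(1-methyl-2,6-dioxocyclohexyl)acetate
Conditions: KOt-Bu, t-BuOH/THF, 0 → 60 °C
Reagents that add atoms: none
Why: C-alkylation of the stabilized enolate of the 2-substituted 1,3-dione with the activated α-halo ester should give the quaternary, still prochiral, diketo ester (enolate alkylation).

Step 2
Reactants: 3 ethyl 2-(1-methyl-2,6-dioxocyclohexyl)acetate
Product: 5 (3aS,7aS)-3a-methylhexahydro-1-benzofuran-2,4-dione, via hydroxy ester 4 (not isolated)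
Conditions: baker's yeast (Saccharomyces cerevisiae), sucrose, H2O, 30 °C; then TsOH (cat.), PhH, reflux
Reagents that add atoms: none
Why: The biocatalytic desymmetrizing reduction distinguishes the two enantiotopic ketones and delivers hydride to one face, which sets C10 and the C1 carbinol (hydroxyl cis to the acetate arm) at once, and the cis hydroxy ester then closes to the cis-fused five-membered lactone (enzymatic ketone reduction, then lactonization).

Step 3
Reactants: 5 (3aS,7aS)-3a-methylhexahydro-1-benzofuran-2,4-dione
Product: 7 2-[(1R,2R)-2-bromo-1-methyl-6-oxocyclohexyl]acetic acid, via silyl ester 6 (not isolated)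
Conditions: Me3SiBr, ZnBr2 (cat.), ClCH2CH2Cl, 60 °C; then H2O
Reagents that add atoms: bromotrimethylsilane (C[Si](C)(C)Br)
Why: Silylation of the lactone carbonyl turns the carboxylate into a leaving group and bromide should open the alkyl C–O bond at C1 by SN2 with inversion, so the α-oxygen becomes the β-bromide cis to the angular methyl while the carboxylic acid needed next is set free, enolate-driven elimination being impossible because C10 is quaternary (lactone cleavage by a halosilane).

Step 4
Reactants: 7 2-[(1R,2R)-2-bromo-1-methyl-6-oxocyclohexyl]acetic acid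
Product: 9 (2R,3R)-3-bromo-2-(iodomethyl)-2-methylcyclohexan-1-one, via acyl hypoiodite 8 (not isolated)
Conditions: PhI(OAc)2, I2, PhH, visible light, 80 °C
Reagents that add atoms: iodine (I-I)
Why: The acyl hypoiodite should fragment under light to CO2 and the primary C9 radical, which iodine traps much faster than the radical can undergo the 1,2-acyl (Dowd–Beckwith-type) shift (Suárez iododecarboxylation, a Hunsdiecker-type reaction).

Step 5
Reactants: 9 (2R,3R)-3-bromo-2-(iodomethyl)-2-methylcyclohexan-1-one
Product: 11 (5R,6R)-5-bromo-6-(iodomethyl)-6-methyl-2-methylidenecyclohexan-1-one, via Mannich base 10 (not isolated)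
Conditions: (CH2O)n, PhNHMe·CF3CO2H, THF, reflux
Reagents that add atoms: paraformaldehyde, reacting as formaldehyde (C=O)
Why: The ketone has a single enolizable position (C4), so Mannich condensation with the iminium ion from formaldehyde and the anilinium salt followed by β-elimination of N-methylaniline should place the exocyclic methylene (C15) on C4 (direct α-methylenation of a ketone).

Step 6
Reactants: 11 (5R,6R)-5-bromo-6-(iodomethyl)-6-methyl-2-methylidenecyclohexan-1-one; 12 2-(bromomethyl)prop-2-enenitrile
Product: 14 (4aR,5R)-5-bromo-8a-hydroxy-4a-methyl-8-methylidenedecahydronaphthalene-2-carbonitrile (mixture at the carbinol carbon and at the nitrile-bearing carbon), via Barbier adduct 13 (not isolated)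
Conditions: Zn dust, THF, 0 °C → rt; then Bu3SnH (slow addition), Et3B, air, PhMe, rt
Reagents that add atoms: none
Why: Zinc inserts into the allylic C–Br bond of 12 and the 2-cyanoallylzinc adds through a six-membered chair (Zimmerman–Traxler) transition state, with allylic transposition and in 1,2 fashion, to the C5 carbonyl of enone 11, forming the C5–C6 bond at the fully substituted carbon and leaving a 2-substituted acrylonitrile in alkoxide 13; the Bu3Sn radical is then expected to abstract iodine from the neopentyl C9–I bond much faster than bromine from the secondary C1–Br bond, and the primary C9 radical adds to the unsubstituted CH2 terminus (C8) of the acrylonitrile before the α-cyano radical at C7 is reduced by Bu3SnH. The closest known reaction types are the Barbier (Dreiding–Schmidt) allylation of ketones with 2-(bromomethyl)acrylic derivatives and the tin-hydride radical conjugate addition of alkyl iodides to acrylonitriles. Ring A closes in the 6-endo-trig radical mode, favoured over 5-exo because the cyano group sits on the internal alkene carbon (a nucleophilic radical attacks the β-carbon of the acceptor) and because C10 and C5 are both fully substituted. The new C5 carbinol centre is set by the face of allylzinc attack, expected mainly anti to the axial C10 methyl, and the C7 centre by hydrogen-atom transfer to the planar α-cyano radical; neither needs control here, because C5 is re-set in steps 7 and 8 and C7 in step 10. The step needs 1,2- over 1,4-addition to the enone (secured by the allylzinc reagent), iodine over bromine abstraction (secured by the rate difference and one equivalent of slowly added Bu3SnH), and absence of the 1,2-acyl (Dowd–Beckwith) shift of a β-keto radical, which the order of events excludes since the ketone is already an alkoxide when C9 becomes a radical.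

Step 7
Reactants: 14 (4aR,5R)-5-bromo-8a-hydroxy-4a-methyl-8-methylidenedecahydronaphthalene-2-carbonitrile
Product: 15 (4aR,5R)-5-bromo-4a-methyl-8-[(phenylselanyl)methyl]-1,2,3,4,4a,5,6,7-octahydronaphthalene-2-carbonitrile (mixture at the nitrile-bearing carbon)
Conditions: PhSeH, ZnI2, ClCH2CH2Cl, rt, dark
Reagents that add atoms: benzeneselenol ([SeH]c1ccccc1)
Why: ZnI2 should ionize the tertiary allylic alcohol to the C5–C4–C15 allyl cation, which benzeneselenol captures at the unhindered primary terminus C15 to give the tetrasubstituted C4=C5 alkene, so that both C5 epimers converge on one compound (Lewis-acid-promoted SN1′ allylic substitution with 1,3-transposition).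

Step 8
Reactants: 15 (4aR,5R)-5-bromo-4a-methyl-8-[(phenylselanyl)methyl]-1,2,3,4,4a,5,6,7-octahydronaphthalene-2-carbonitrile
Product: 18 (4aR,5R,8aR)-5-bromo-8a-hydroxy-4a-methyl-8-methylidenedecahydronaphthalene-2-carbonitrile (mixture at the nitrile-bearing carbon), via selenoxide 16 (not isolated), via selenenate ester 17 (not isolated)
Conditions: 30% H2O2, pyridine, CH2Cl2, 0 °C → rt
Reagents that add atoms: hydrogen peroxide (OO)
Why: Oxidation to the allylic selenoxide should trigger the irreversible [2,3]-sigmatropic shift that returns oxygen to C5 and the double bond to the exocyclic C4=C15 position, the oxygen being delivered suprafacially to the face of the C4=C5 bond anti to the axial C10 methyl (the face also taken by peracids and singlet oxygen on 10-methyl-Δ4-octalins), which gives the 5α-carbinol and the trans ring fusion (selenoxide [2,3] rearrangement, the selenium counterpart of the Mislow–Evans rearrangement).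

Step 9
Reactants: 18 (4aR,5R,8aR)-5-bromo-8a-hydroxy-4a-methyl-8-methylidenedecahydronaphthalene-2-carbonitrile
Product: 20 (4aR,5R,8aR)-5-bromo-8a-hydroxy-4a-methyl-8-methylidenedecahydronaphthalene-2-carbaldehyde (mixture at the formyl-bearing carbon), via aldimine 19 (not isolated)
Conditions: i-Bu2AlH, CH2Cl2, −78 °C; then aq. potassium sodium tartrate (KNaC4H4O6)
Reagents that add atoms: water (O)
Why: i-Bu2AlH adds one hydride to the nitrile to give an N-aluminio aldimine that is stable at low temperature and hydrolyses to the aldehyde on work-up, while the bromide, the alkene and the tertiary alcohol (as its aluminium alkoxide) should be inert (partial reduction of a nitrile).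

Step 10
Reactants: 20 (4aR,5R,8aR)-5-bromo-8a-hydroxy-4a-methyl-8-methylidenedecahydronaphthalene-2-carbaldehyde
Product: 21 (1R,4aR,6R,8aR)-1-bromo-6-ethynyl-8a-methyl-4-methylidenedecahydronaphthalen-4a-ol
Conditions: dimethyl (1-diazo-2-oxopropyl)phosphonate, K2CO3, MeOH, 0 °C → rt
Reagents that add atoms: dimethyl (1-diazo-2-oxopropyl)phosphonate (COP(=O)(OC)C(=[N+]=[N-])C(C)=O)
Why: Under the mildly basic conditions the aldehyde α-centre (C7) equilibrates through the enolate, the axial epimer being held back as its bridged lactol with the axial 5α-hydroxyl, so the equatorial aldehyde should be the one homologated to the terminal alkyne, which fixes the C7 substituent equatorial and cis to the angular methyl (Seyferth–Gilbert homologation, Ohira–Bestmann variant).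

Step 11
Reactants: 22 2-methylbut-1-en-3-yne
Product: 24 (1E)-1-iodo-3-methylbuta-1,3-diene, via dienylzirconocene 23 (not isolated)
Conditions: Cp2Zr(H)Cl, THF, rt; then I2, 0 °C
Reagents that add atoms: iodine (I-I)
Why: Cp2Zr(H)Cl should add Zr–H syn across the terminal alkyne in preference to the 1,1-disubstituted alkene, with zirconium on the terminal carbon, and iodinolysis with retention gives the E-dienyl iodide (hydrozirconation–iodination).

Step 12
Reactants: 21 (1R,4aR,6R,8aR)-1-bromo-6-ethynyl-8a-methyl-4-methylidenedecahydronaphthalen-4a-ol; 24 (1E)-1-iodo-3-methylbuta-1,3-diene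
Product: 26 (1R,4aR,6R,8aR)-1-bromo-8a-methyl-4-methylidene-6-[(2E,4E)-6-methylhepta-2,4,6-trien-2-yl]decahydronaphthalen-4a-ol, via alkenylalane 25 (not isolated)
Conditions: Me3Al, Cp2ZrCl2 (cat.), ClCH2CH2Cl, 0 °C → rt; then 24, Pd(PPh3)4 (cat.), ZnCl2 (cat.), THF, rt
Reagents that add atoms: trimethylaluminium (C[Al](C)C)
Why: Zirconium-catalysed syn-methylalumination should place the methyl group on the internal and aluminium on the terminal alkyne carbon, and palladium-catalysed coupling of the alkenylalane with the E-dienyl iodide proceeds with retention at both partners to give the 2E,4E-triene, the hydroxyl being carried as its aluminium alkoxide (Negishi carboalumination and cross-coupling).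

Compound list
1 | 2-methylcyclohexane-1,3-dione | CC1C(=O)CCCC1=O | starting material
2 | ethyl bromoacetate | CCOC(=O)CBr | starting material
3 | ethyl 2-(1-methyl-2,6-dioxocyclohexyl)acetate | CCOC(=O)CC1(C)C(=O)CCCC1=O | intermediate
4 | ethyl 2-[(1S,2S)-2-hydroxy-1-methyl-6-oxocyclohexyl]acetate | CCOC(=O)C[C@@]1(C)[C@@H](O)CCCC1=O | intermediate
5 | (3aS,7aS)-3a-methylhexahydro-1-benzofuran-2,4-dione (cis-fused keto lactone) | O=C1CCC[C@@H]2OC(=O)C[C@]12C | intermediate
6 | trimethylsilyl 2-[(1R,2R)-2-bromo-1-methyl-6-oxocyclohexyl]acetate | C[Si](C)(C)OC(=O)C[C@@]1(C)[C@H](Br)CCCC1=O | intermediate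
7 | 2-[(1R,2R)-2-bromo-1-methyl-6-oxocyclohexyl]acetic acid (bromine cis to the methyl) | OC(=O)C[C@@]1(C)[C@H](Br)CCCC1=O | intermediate
8 | 2-[(1R,2R)-2-bromo-1-methyl-6-oxocyclohexyl]acetyl hypoiodite | O=C(OI)C[C@@]1(C)[C@H](Br)CCCC1=O | intermediate
9 | (2R,3R)-3-bromo-2-(iodomethyl)-2-methylcyclohexan-1-one | IC[C@@]1(C)[C@H](Br)CCCC1=O | intermediate
10 | (5R,6R)-5-bromo-6-(iodomethyl)-6-methyl-2-[(N-methylanilino)methyl]cyclohexan-1-one (both epimers at C2 of the ring) | CN(CC1CC[C@@H](Br)[C@](C)(CI)C1=O)c1ccccc1 | intermediate
11 | (5R,6R)-5-bromo-6-(iodomethyl)-6-methyl-2-methylidenecyclohexan-1-one | C=C1CC[C@@H](Br)[C@](C)(CI)C1=O | intermediate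
12 | 2-(bromomethyl)prop-2-enenitrile | C=C(CBr)C#N | starting material
13 | 2-{[(2R,3R)-3-bromo-1-hydroxy-2-(iodomethyl)-2-methyl-6-methylidenecyclohexyl]methyl}prop-2-enenitrile (both carbinol epimers; present as the zinc alkoxide) | N#CC(=C)CC1(O)C(=C)CC[C@@H](Br)[C@]1(C)CI | intermediate
14 | (4aR,5R)-5-bromo-8a-hydroxy-4a-methyl-8-methylidenedecahydronaphthalene-2-carbonitrile (mixture at C2 and C8a) | N#CC1CC[C@@]2(C)[C@H](Br)CCC(=C)C2(O)C1 | intermediate
15 | (4aR,5R)-5-bromo-4a-methyl-8-[(phenylselanyl)methyl]-1,2,3,4,4a,5,6,7-octahydronaphthalene-2-carbonitrile (mixture at C2) | N#CC1CC[C@@]2(C)[C@H](Br)CCC(C[Se]c3ccccc3)=C2C1 | intermediate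
16 | (4aR,5R)-8-[(benzeneseleninyl)methyl]-5-bromo-4a-methyl-1,2,3,4,4a,5,6,7-octahydronaphthalene-2-carbonitrile (mixture at C2) | N#CC1CC[C@@]2(C)[C@H](Br)CCC(C[Se](=O)c3ccccc3)=C2C1 | intermediate
17 | (4aR,5R,8aR)-5-bromo-4a-methyl-8-methylidene-8a-[(phenylselanyl)oxy]decahydronaphthalene-2-carbonitrile (mixture at C2) | N#CC1CC[C@@]2(C)[C@H](Br)CCC(=C)[C@]2(O[Se]c3ccccc3)C1 | intermediate
18 | (4aR,5R,8aR)-5-bromo-8a-hydroxy-4a-methyl-8-methylidenedecahydronaphthalene-2-carbonitrile (hydroxyl trans to the methyl, trans-fused; mixture at C2) | N#CC1CC[C@@]2(C)[C@H](Br)CCC(=C)[C@]2(O)C1 | intermediate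
19 | (1R,4aR,8aR)-1-bromo-6-(iminomethyl)-8a-methyl-4-methylidenedecahydronaphthalen-4a-ol (written as the free imine; present as the N-aluminium derivative) | N=CC1CC[C@@]2(C)[C@H](Br)CCC(=C)[C@]2(O)C1 | intermediate
20 | (4aR,5R,8aR)-5-bromo-8a-hydroxy-4a-methyl-8-methylidenedecahydronaphthalene-2-carbaldehyde (mixture at C2) | O=CC1CC[C@@]2(C)[C@H](Br)CCC(=C)[C@]2(O)C1 | intermediate
21 | (1R,4aR,6R,8aR)-1-bromo-6-ethynyl-8a-methyl-4-methylidenedecahydronaphthalen-4a-ol | C#C[C@@H]1CC[C@@]2(C)[C@H](Br)CCC(=C)[C@]2(O)C1 | intermediate
22 | 2-methylbut-1-en-3-yne | C=C(C)C#C | starting material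
23 | chloridobis(cyclopentadienyl)[(1E)-3-methylbuta-1,3-dien-1-yl]zirconium | C=C(C)/C=C/[Zr](Cl)(C1C=CC=C1)C1C=CC=C1 | intermediate
24 | (1E)-1-iodo-3-methylbuta-1,3-diene | C=C(C)/C=C/I | intermediate
25 | dimethyl[(1E)-2-(ring C6 of 21)prop-1-en-1-yl]alumane, the syn-methylalumination product of 21 (hydroxyl written free; present as the aluminium alkoxide) | C[Al](C)/C=C(\C)[C@@H]1CC[C@@]2(C)[C@H](Br)CCC(=C)[C@]2(O)C1 | intermediate
26 | (1R,4aR,6R,8aR)-1-bromo-8a-methyl-4-methylidene-6-[(2E,4E)-6-methylhepta-2,4,6-trien-2-yl]decahydronaphthalen-4a-ol | C=C(C)/C=C/C=C(\C)[C@@H]1CC[C@@]2(C)[C@H](Br)CCC(=C)[C@]2(O)C1 | target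

Total step count: 12
Longest linear sequence: 11 steps (steps 1 to 10 and step 12)

Steps most likely to fail

Step 8: the oxygen may be delivered with poor facial selectivity in the [2,3] shift (attack syn to the C10 methyl through the ring-flipped conformer), which would give the cis-fused 5-epi carbinol. The fallback sets out from 14, comes back at 18, and moves the stereo-determining event to a peracid epoxidation. Babler–Dauben oxidative transposition of 14 with pyridinium chlorochromate, C5H5NH[CrO3Cl], in CH2Cl2 should give (4aR,5R)-5-bromo-8-formyl-4a-methyl-1,2,3,4,4a,5,6,7-octahydronaphthalene-2-carbonitrile F2. Luche reduction (NaBH4, CeCl3·7H2O, MeOH) then gives the allylic alcohol (4aR,5R)-5-bromo-8-(hydroxymethyl)-4a-methyl-1,2,3,4,4a,5,6,7-octahydronaphthalene-2-carbonitrile F3. mCPBA (NaHCO3, CH2Cl2) should epoxidize the tetrasubstituted alkene anti to the angular methyl to the 8,8a-epoxy alcohol F4. PPh3, I2 and imidazole convert the primary alcohol to the epoxy iodide F5. Zinc dust in EtOH/AcOH then effects reductive 1,2-elimination across C15–C4 with opening of the oxirane to 18.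

Step 3: bromide displacement at the neopentyl-type secondary carbon may be too slow, so that elimination toward C2 or acid-induced side reactions of the ketone take over. The fallback sets out from 4, isolated instead of lactonized, and comes back at 7. Appel bromination (CBr4, PPh3, CH2Cl2, 0 °C → rt) replaces the free hydroxyl with inversion through an oxyphosphonium leaving group and an external bromide, giving ethyl 2-[(1R,2R)-2-bromo-1-methyl-6-oxocyclohexyl]acetate F1. Acidic ester hydrolysis (aq. HBr, AcOH, 50 °C) then gives 7.

Step 6: in the radical stage, reduction of the C9 radical before ring closure or competing abstraction of the C1 bromine may erode the annulation, and addition to the hindered carbonyl may be incomplete in the presence of the tin reagents. The fallback sets out from 11 and 12, comes back at 14, and separates the two events. Barbier allylation with indium powder in THF/H2O gives 13, which is isolated. The ring is then closed with SmI2, HMPA and t-BuOH in THF at −78 °C, a single-electron reductive conjugate addition of the alkyl iodide to the unsaturated nitrile that needs no tin hydride and is expected to discriminate the iodide from the secondary bromide; no compound outside the list arises (none, F0).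

Further compounds
F1 | step 3 | ethyl 2-[(1R,2R)-2-bromo-1-methyl-6-oxocyclohexyl]acetate | CCOC(=O)C[C@@]1(C)[C@H](Br)CCCC1=O
F0 | step 6 | none | none
F2 | step 8 | (4aR,5R)-5-bromo-8-formyl-4a-methyl-1,2,3,4,4a,5,6,7-octahydronaphthalene-2-carbonitrile (mixture at C2) | N#CC1CC[C@@]2(C)[C@H](Br)CCC(C=O)=C2C1
F3 | step 8 | (4aR,5R)-5-bromo-8-(hydroxymethyl)-4a-methyl-1,2,3,4,4a,5,6,7-octahydronaphthalene-2-carbonitrile (mixture at C2) | N#CC1CC[C@@]2(C)[C@H](Br)CCC(CO)=C2C1
F4 | step 8 | 8,8a-epoxide of F3 with the oxirane oxygen anti to the 4a-methyl (mixture at C2) | N#CC1CC[C@@]2(C)[C@H](Br)CC[C@@]3(CO)O[C@@]23C1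
F5 | step 8 | iodide of F4, 8-(iodomethyl)-8,8a-epoxide with the oxirane oxygen anti to the 4a-methyl (mixture at C2) | N#CC1CC[C@@]2(C)[C@H](Br)CC[C@@]3(CI)O[C@@]23C1
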